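**Retrosynthetic overview**
1. Target 23 comes from aldol adduct 20 by one-pot acetylation and E1cB loss of acetic acid, which gives the C7=C8 alkene and the C12 acetate.
2. Adduct 20 comes from an aldol union (C7–C8) of hydroxycyclopentenone 11 with the Z-enal 18.
3. Cyclopentenone 11 comes from furan 8 by an enantioselective aqueous Piancatelli rearrangement: water forms the C12–O bond at the alkyl-bearing furan carbon, and the only ring of the molecule closes in the same step.
4. Furan 8 comes from furfuryl alcohol and dienyl bromide 5, itself made from 1-bromopent-2-yne and propargyl alcohol.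
5. Enal 18 comes from ynone 14 (acyl Sonogashira) by transfer hydrogenation (sets C4), acetylation, cis-semihydrogenation and acetal hydrolysis.

Assumption: late compounds carry prostanoid locants (C1 ester carbon, cyclopentenone C8–C12, C20 terminal methyl), and the sense of induction in step 5 is not assigned in advance, the first run showing which hand of the acid is needed.

**Route**

Step 1
Reactants: 1 1-bromopent-2-yne; 2 prop-2-yn-1-ol
Product: 3 octa-2,5-diyn-1-ol
Conditions: CuI (1 equiv), NaI (1 equiv), K2CO3 (1.5 equiv), DMF, rt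
Reagents that add atoms: none
Why: The copper acetylide formed from the terminal alkyne under carbonate base displaces the propargylic bromide (copper-mediated alkyne–propargyl halide coupling) to give the skipped diyne without allene formation.

Step 2
Reactants: 3 octa-2,5-diyn-1-ol
Product: 4 (2Z,5Z)-octa-2,5-dien-1-ol
Conditions: H2 (1 atm), Pd/CaCO3 poisoned with Pb(OAc)2, quinoline, MeOH, rt
Reagents that add atoms: none
Why: Syn semihydrogenation on lead-poisoned palladium sets both Z alkenes and stops at the diene.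

Step 3
Reactants: 4 (2Z,5Z)-octa-2,5-dien-1-ol
Product: 5 (2Z,5Z)-1-bromoocta-2,5-diene
Conditions: CBr4, PPh3, CH2Cl2, 0 °C
Reagents that add atoms: carbon tetrabromide, BrC(Br)(Br)Br
Why: Appel bromination converts the primary allylic alcohol by SN2 at low temperature, without allylic shift or Z to E isomerization.

Step 4
Reactants: 6 furan-2-ylmethanol; 5 (2Z,5Z)-1-bromoocta-2,5-diene
Product: 8 {5-[(2Z,5Z)-octa-2,5-dien-1-yl]furan-2-yl}methanol, via dilithio furfuryl alkoxide 7 (not isolated)
Conditions: n-BuLi (2.2 equiv), TMEDA, THF, −78 to 0 °C; then 5 (0.9 equiv), −78 °C to rt; then H2O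
Reagents that add atoms: none
Why: The lithium alkoxide is lithiated at the free furan α-position (C5), and the furyllithium alkylates the primary allylic bromide by SN2 (lithiation/alkylation), leaving the Z,Z-diene untouched.

Step 5
Reactants: 8 {5-[(2Z,5Z)-octa-2,5-dien-1-yl]furan-2-yl}methanol
Product: 11 (4R)-4-hydroxy-4-[(2Z,5Z)-octa-2,5-dien-1-yl]cyclopent-2-en-1-one, via hemiketal 9 (not isolated), via dienol ketone 10 (not isolated)
Conditions: 3,3′-bis(2,4,6-triisopropylphenyl)-1,1′-binaphthyl-2,2′-diyl N-triflylphosphoramide (10 mol%; acid enantiomer chosen for (4R)-11), H2O (10 equiv), toluene, 40 °C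
Reagents that add atoms: water, O
Why: Proposed new method: an enantioselective aqueous Piancatelli rearrangement of a primary 5-alkylfurfuryl alcohol, in which the strong chiral Brønsted acid ionizes the carbinol to the furanoxonium ion, water forms the C12–O bond at the alkyl-bearing furan carbon (9), ring opening gives 10, and its O-protonated hydroxypentadienyl cation, held by two hydrogen bonds to the chiral phosphoramide anion, closes by 4π conrotation in one sense only, fixing the quaternary carbinol centre as R in 11 (the same arrangement is 12S in the target); the closest known reactions are the racemic acid-promoted Piancatelli rearrangement of 5-methylfurylcarbinols and the chiral Brønsted-acid-controlled aza-Piancatelli and Nazarov cyclizations.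

Step 6
Reactants: 12 methyl 4-chloro-4-oxobutanoate; 13 3,3-diethoxyprop-1-yne
Product: 14 methyl 7,7-diethoxy-4-oxohept-5-ynoate
Conditions: PdCl2(PPh3)2 (2 mol%), CuI (4 mol%), Et3N, THF, rt
Reagents that add atoms: none
Why: Acyl Sonogashira coupling of the acid chloride with the terminal alkyne gives the ynone, with the aldehyde carbon carried as its diethyl acetal.

Step 7
Reactants: 14 methyl 7,7-diethoxy-4-oxohept-5-ynoate
Product: 15 methyl (4R)-7,7-diethoxy-4-hydroxyhept-5-ynoate
Conditions: Ru[(R,R)-TsDPEN](p-cymene) (1 mol%), i-PrOH, rt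
Reagents that add atoms: none
Why: Noyori asymmetric transfer hydrogenation of the alkynyl ketone under base-free conditions, in which the alkynyl group takes the place of the aryl group in the six-membered hydride-transfer transition state, so the (R,R) catalyst delivers hydride to the face that gives 4R.

Step 8
Reactants: 15 methyl (4R)-7,7-diethoxy-4-hydroxyhept-5-ynoate
Product: 16 methyl (4R)-4-acetoxy-7,7-diethoxyhept-5-ynoate
Conditions: Ac2O, pyridine, DMAP (5 mol%), CH2Cl2, 0 °C
Reagents that add atoms: acetic anhydride, CC(=O)OC(C)=O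
Why: DMAP-catalysed O-acylation at oxygen leaves C4 untouched and blocks lactonization of the γ-hydroxy ester.

Step 9
Reactants: 16 methyl (4R)-4-acetoxy-7,7-diethoxyhept-5-ynoate
Product: 17 methyl (4R,5Z)-4-acetoxy-7,7-diethoxyhept-5-enoate
Conditions: H2 (1 atm), Pd/CaCO3 poisoned with Pb(OAc)2, quinoline, EtOAc, rt
Reagents that add atoms: none
Why: Syn semihydrogenation of the alkyne gives the 5Z alkene, with the propargylic acetate and the acetal unchanged.

Step 10
Reactants: 17 methyl (4R,5Z)-4-acetoxy-7,7-diethoxyhept-5-enoate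
Product: 18 methyl (4R,5Z)-4-acetoxy-7-oxohept-5-enoate
Conditions: SiO2, 10% aq. oxalic acid, CH2Cl2, 0 °C; used at once
Reagents that add atoms: water, O
Why: Mild heterogeneous acetal hydrolysis on wet acidic silica releases the Z-enal at low temperature, before acid-promoted Z to E isomerization can compete.

Step 11
Reactants: 11 (4R)-4-hydroxy-4-[(2Z,5Z)-octa-2,5-dien-1-yl]cyclopent-2-en-1-one; 18 methyl (4R,5Z)-4-acetoxy-7-oxohept-5-enoate
Product: 20 methyl (4R,5Z,12S,14Z,17Z)-4-acetoxy-7,12-dihydroxy-9-oxoprosta-5,10,14,17-tetraenoate (mixture of C7/C8 epimers), via dilithium dienolate 19 (not isolated)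
Conditions: LiN(i-Pr)2 (2.1 equiv), THF, −78 °C; then 18, −78 °C, 15 min; AcOH quench at −78 °C
Reagents that add atoms: none
Why: The only enolizable position of 11 (C8) gives a cross-conjugated lithium enolate whose β-alkoxide is a poor leaving group, and it adds 1,2 to the aldehyde (aldol addition) faster than it touches the ester or acetate; the new C7 and C8 centres are removed in step 12, while C4 and C12 are untouched.

Step 12
Reactants: 20 methyl (4R,5Z,12S,14Z,17Z)-4-acetoxy-7,12-dihydroxy-9-oxoprosta-5,10,14,17-tetraenoate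
Product: 23 methyl (4R,5Z,7E,12S,14Z,17Z)-4,12-diacetoxy-9-oxoprosta-5,7,10,14,17-pentaenoate, via C7 acetate 21 (not isolated), via hydroxy dienone 22 (not isolated)
Conditions: Ac2O (10 equiv), DMAP (1 equiv), Et3N (10 equiv), CH2Cl2, 0 °C to rt, dark
Reagents that add atoms: acetic anhydride, CC(=O)OC(C)=O
Why: Acetylation of the C7 hydroxyl is followed by E1cB loss of acetic acid (completing the aldol condensation) to the cross-conjugated dienone, expected mainly as the 7E isomer with C6 anti to the C9 carbonyl (minor 7Z isomer removed by chromatography), and the tertiary C12 hydroxyl is then acetylated under DMAP catalysis (Steglich-type acylation) without touching either stereocentre.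

**Compound list**
1 | 1-bromopent-2-yne | CCC#CCBr | starting material
2 | prop-2-yn-1-ol | C#CCO | starting material
3 | octa-2,5-diyn-1-ol | CCC#CCC#CCO | intermediate
4 | (2Z,5Z)-octa-2,5-dien-1-ol | CC/C=C\C/C=C\CO | intermediate
5 | (2Z,5Z)-1-bromoocta-2,5-diene | CC/C=C\C/C=C\CBr | intermediate
6 | furan-2-ylmethanol (furfuryl alcohol) | OCc1ccco1 | starting material
7 | lithium (5-lithiofuran-2-yl)methanolate | [Li]OCc1ccc([Li])o1 | intermediate
8 | {5-[(2Z,5Z)-octa-2,5-dien-1-yl]furan-2-yl}methanol | CC/C=C\C/C=C\Cc1ccc(CO)o1 | intermediate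
9 | 5-methylidene-2-[(2Z,5Z)-octa-2,5-dien-1-yl]-2,5-dihydrofuran-2-ol | C=C1C=CC(O)(C/C=C\C/C=C\CC)O1 | intermediate
10 | (3Z,7Z,10Z)-2-hydroxytrideca-1,3,7,10-tetraen-5-one | C=C(O)/C=C\C(=O)C/C=C\C/C=C\CC | intermediate
11 | (4R)-4-hydroxy-4-[(2Z,5Z)-octa-2,5-dien-1-yl]cyclopent-2-en-1-one | CC/C=C\C/C=C\C[C@]1(O)C=CC(=O)C1 | intermediate
12 | methyl 4-chloro-4-oxobutanoate | COC(=O)CCC(Cl)=O | starting material
13 | 3,3-diethoxyprop-1-yne | CCOC(OCC)C#C | starting material
14 | methyl 7,7-diethoxy-4-oxohept-5-ynoate | COC(=O)CCC(=O)C#CC(OCC)OCC | intermediate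
15 | methyl (4R)-7,7-diethoxy-4-hydroxyhept-5-ynoate | COC(=O)CC[C@@H](O)C#CC(OCC)OCC | intermediate
16 | methyl (4R)-4-acetoxy-7,7-diethoxyhept-5-ynoate | COC(=O)CC[C@@H](OC(C)=O)C#CC(OCC)OCC | intermediate
17 | methyl (4R,5Z)-4-acetoxy-7,7-diethoxyhept-5-enoate | COC(=O)CC[C@@H](OC(C)=O)/C=C\C(OCC)OCC | intermediate
18 | methyl (4R,5Z)-4-acetoxy-7-oxohept-5-enoate | COC(=O)CC[C@@H](OC(C)=O)/C=C\C=O | intermediate
19 | dilithium salt of 11 (C12 alkoxide, C8–C9 enolate) | CC/C=C\C/C=C\C[C@]1(O[Li])C=CC(O[Li])=C1 | intermediate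
20 | methyl (4R,5Z,12S,14Z,17Z)-4-acetoxy-7,12-dihydroxy-9-oxoprosta-5,10,14,17-tetraenoate (C7/C8 epimers) | CC/C=C\C/C=C\C[C@]1(O)C=CC(=O)C1C(O)/C=C\[C@@H](CCC(=O)OC)OC(C)=O | intermediate
21 | methyl (4R,5Z,12S,14Z,17Z)-4,7-diacetoxy-12-hydroxy-9-oxoprosta-5,10,14,17-tetraenoate (C7/C8 epimers) | CC/C=C\C/C=C\C[C@]1(O)C=CC(=O)C1C(OC(C)=O)/C=C\[C@@H](CCC(=O)OC)OC(C)=O | intermediate
22 | methyl (4R,5Z,7E,12S,14Z,17Z)-4-acetoxy-12-hydroxy-9-oxoprosta-5,7,10,14,17-pentaenoate | CC/C=C\C/C=C\C[C@]1(O)C=CC(=O)/C1=C/C=C\[C@@H](CCC(=O)OC)OC(C)=O | intermediate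
23 | methyl (4R,5Z,7E,12S,14Z,17Z)-4,12-diacetoxy-9-oxoprosta-5,7,10,14,17-pentaenoate | CC/C=C\C/C=C\C[C@]1(OC(C)=O)C=CC(=O)/C1=C/C=C\[C@@H](CCC(=O)OC)OC(C)=O | target

**Step count**
Total: 12 steps. Longest linear sequence: 7 steps (1→2→3→4→5→11→12, or equally 6→7→8→9→10→11→12).

**Steps most likely to fail**

Step 5 (the proposed new rearrangement). The risks are weak ionization of a primary furfuryl alcohol, furan oligomerization and low enantioselectivity. The fallback sets out from 8 and uses known chemistry only. The rearrangement is run without chiral control under established Piancatelli conditions (ZnCl2, dioxane/H2O, reflux, or Dy(OTf)3, MeCN/H2O, 80 °C) to give racemic 4-hydroxy-4-[(2Z,5Z)-octa-2,5-dien-1-yl]cyclopent-2-en-1-one F1. F1 is resolved by preparative supercritical-fluid chromatography on an amylose tris(3,5-dimethylphenylcarbamate) phase, and the R enantiomer is 11, where the route is rejoined.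

Step 11 (aldol with the labile Z-enal). The risks are Z to E isomerization or decomposition of 18 before or during addition. The fallback sets out from 16 and keeps C5–C6 as an alkyne through the union. The acetal of 16 is hydrolysed on wet SiO2/oxalic acid to methyl (4R)-4-acetoxy-7-oxohept-5-ynoate F2. F2 is added to dienolate 19 (made from 11 as before) to give methyl (4R,12S,14Z,17Z)-4-acetoxy-7,12-dihydroxy-9-oxoprosta-10,14,17-trien-5-ynoate F3. Ac2O/DMAP/Et3N takes F3 through its 7-acetate F4 and the hydroxy enynone F5 to the 5,6-didehydro diacetate F6. Semihydrogenation of the single alkyne (H2, Pd/CaCO3 poisoned with Pb(OAc)2, quinoline, EtOAc) sets 5Z last and comes back to the route at 23.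

Step 12 (one-pot acetylation, elimination and tertiary acetylation). The risks are a poor 7E/7Z ratio, DMAP-induced isomerization of the 5Z alkene and incomplete acetylation of the hindered C12 hydroxyl. The fallback sets out from 20 and separates the events. MsCl/Et3N in CH2Cl2 at −20 °C gives the C7 mesylate F7, which eliminates on warming with Et3N to 22. Here 22 is isolated, and its free hydroxyl allows the 7E and 7Z isomers to be separated on silica. The tertiary alcohol is then acetylated by Lewis-acid catalysis (Ac2O, Sc(OTf)3 1 mol%, MeCN, −20 °C) instead of nucleophilic catalysis, coming back to the route at 23.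

**Further compounds**
F1 | step 5 | racemic 4-hydroxy-4-[(2Z,5Z)-octa-2,5-dien-1-yl]cyclopent-2-en-1-one | CC/C=C\C/C=C\CC1(O)C=CC(=O)C1
F2 | step 11 | methyl (4R)-4-acetoxy-7-oxohept-5-ynoate | COC(=O)CC[C@@H](OC(C)=O)C#CC=O
F3 | step 11 | methyl (4R,12S,14Z,17Z)-4-acetoxy-7,12-dihydroxy-9-oxoprosta-10,14,17-trien-5-ynoate (C7/C8 epimers) | CC/C=C\C/C=C\C[C@]1(O)C=CC(=O)C1C(O)C#C[C@@H](CCC(=O)OC)OC(C)=O
F4 | step 11 | methyl (4R,12S,14Z,17Z)-4,7-diacetoxy-12-hydroxy-9-oxoprosta-10,14,17-trien-5-ynoate (C7/C8 epimers) | CC/C=C\C/C=C\C[C@]1(O)C=CC(=O)C1C(OC(C)=O)C#C[C@@H](CCC(=O)OC)OC(C)=O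
F5 | step 11 | methyl (4R,7E,12S,14Z,17Z)-4-acetoxy-12-hydroxy-9-oxoprosta-7,10,14,17-tetraen-5-ynoate | CC/C=C\C/C=C\C[C@]1(O)C=CC(=O)/C1=C/C#C[C@@H](CCC(=O)OC)OC(C)=O
F6 | step 11 | methyl (4R,7E,12S,14Z,17Z)-4,12-diacetoxy-9-oxoprosta-7,10,14,17-tetraen-5-ynoate | CC/C=C\C/C=C\C[C@]1(OC(C)=O)C=CC(=O)/C1=C/C#C[C@@H](CCC(=O)OC)OC(C)=O
F7 | step 12 | methyl (4R,5Z,12S,14Z,17Z)-4-acetoxy-12-hydroxy-7-(methanesulfonyloxy)-9-oxoprosta-5,10,14,17-tetraenoate (C7/C8 epimers) | CC/C=C\C/C=C\C[C@]1(O)C=CC(=O)C1C(OS(C)(=O)=O)/C=C\[C@@H](CCC(=O)OC)OC(C)=O
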